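The ten-membered ring is closed last, at C2–C3 (C1 is the ring carbon bearing the exocyclic methylene, C2 and C3 the CH2 groups leading to the cyclobutane fusion carbon C4). Zerovalent palladium turns an allylic carbonate on C2 into a π-allyl in which C2 and the methylene carbon are equivalent termini on C1; the bis(phenylsulfonyl) carbanion on C3 attacks it, so one operation forms the C2–C3 bond and the macrocycle without any regiochemical issue. The precursor is the open chain carrying a CH(SO2Ph)2 group on the fully substituted cyclobutane, a silyl-protected 2-(hydroxymethyl)vinyl group on C8 and the lavandulol-derived C9–C10 end, with all five stereocentres in place.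

Key step: step 23

Remark: locants continue round the ring: C5 quaternary fusion carbon bearing CH3, C6 and C7 CH2, C8 CH bearing the three-carbon side chain, C9 CH2, C10 CH bearing prenyl; C11 is the cyclobutane CH2 and C12 the cyclobutane CH bearing isopropenyl.
Remark: the sense of induction of the ferrocenyl ligand in step 1 is not predicted, so the antipode that gives the (3R) ketone is assumed to be chosen; the bis-sulfone is built by sulfonylation and not by sulfur oxidation, so that no oxidant meets the alkenes; 2-bromo-3-(tert-butyldimethylsilyloxy)prop-1-ene is taken as a purchased reagent.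

Step 1
Reactants: 1 2-methylcyclopent-2-en-1-one
Product: 3 (2R,3R)-2-methyl-3-(prop-1-en-2-yl)-2-(prop-2-en-1-yl)cyclopentan-1-one, via bromomagnesium enolate 2 (not isolated)
Conditions: CH2=C(CH3)MgBr, CuBr·SMe2 (5 mol %), (R)-1-[(S)-2-(diphenylphosphino)ferrocenyl]ethyldicyclohexylphosphine or its antipode (6 mol %), t-BuOMe, −78 °C; then allyl iodide, DMPU, −78 °C to rt
Reagents that add atoms: isopropenylmagnesium bromide CC(=C)[Mg]Br; allyl iodide C=CCI
Why: Copper-catalysed asymmetric conjugate addition of a Grignard reagent to an α-substituted cyclic enone with alkylation of the enolate in the same flask: the ligand on monovalent copper decides the face to which isopropenyl is delivered (the future C12), and allyl iodide then attacks the enolate anti to that group, so the quaternary centre (the future C5) forms with methyl cis to isopropenyl.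

Step 2
Reactants: 3 (2R,3R)-2-methyl-3-(prop-1-en-2-yl)-2-(prop-2-en-1-yl)cyclopentan-1-one
Product: 5 (2R,3R)-5-diazo-2-methyl-3-(prop-1-en-2-yl)-2-(prop-2-en-1-yl)cyclopentan-1-one, via trifluoroacetyl ketone 4 (not isolated)
Conditions: LiN(SiMe3)2, THF, −78 °C, then CF3CO2CH2CF3; MsN3, Et3N, H2O, MeCN, rt
Reagents that add atoms: methanesulfonyl azide CS(=O)(=O)N=[N+]=[N-]
Why: Regitz-type deacylative diazo transfer: the ketone can enolise only toward the CH2 remote from the quaternary carbon, so trifluoroacetylation and diazo transfer occur there and no stereocentre is touched.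

Step 3
Reactants: 5 (2R,3R)-5-diazo-2-methyl-3-(prop-1-en-2-yl)-2-(prop-2-en-1-yl)cyclopentan-1-one
Product: 7 methyl (1R,2R,3R)-2-methyl-3-(prop-1-en-2-yl)-2-(prop-2-en-1-yl)cyclobutane-1-carboxylate, via ketene 6 (not isolated)
Conditions: hν (medium-pressure Hg lamp, Pyrex), MeOH, 0 °C
Reagents that add atoms: methanol CO
Why: Photochemical Wolff rearrangement with ring contraction: the quaternary carbon migrates with retention to the carbene carbon, and methanol adds to the ketene with protonation of the new ring carbon (C4) from the face opposite the transannular isopropenyl group and the C5 methyl, which should place the ester cis to both.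

Step 4
Reactants: 7 methyl (1R,2R,3R)-2-methyl-3-(prop-1-en-2-yl)-2-(prop-2-en-1-yl)cyclobutane-1-carboxylate
Product: 8 [(1R,2R,3R)-2-methyl-3-(prop-1-en-2-yl)-2-(prop-2-en-1-yl)cyclobutyl]methanol (C3 alcohol)
Conditions: LiAlH4, Et2O, 0 °C
Reagents that add atoms: none
Why: Hydride reduction of the ester gives the primary alcohol (C3) without touching a stereocentre.

Step 5
Reactants: 8 C3 alcohol
Product: 9 triethylsilyl ether of 8
Conditions: Et3SiCl, imidazole, CH2Cl2, 0 °C
Reagents that add atoms: chlorotriethylsilane CC[Si](Cl)(CC)CC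
Why: Silylation of the primary alcohol; the triethylsilyl group is chosen because it can later be removed in the presence of a tert-butyldimethylsilyl ether.

Step 6
Reactants: 9 triethylsilyl ether of 8
Product: 11 C8 alcohol (9 with 3-hydroxypropyl in place of allyl), via catechol boronate 10 (not isolated)
Conditions: catecholborane, RhCl(PPh3)3 (2 mol %), THF, 0 °C to rt; then NaOH, H2O2, 0 °C
Reagents that add atoms: hydrogen peroxide OO
Why: Rhodium-catalysed hydroboration followed by oxidation: catecholborane under this catalysis adds far faster to the monosubstituted allyl terminus than to the hindered 1,1-disubstituted isopropenyl group and gives the anti-Markovnikov primary alcohol (C8).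

Step 7
Reactants: 11 C8 alcohol
Product: 12 2,4,6-triisopropylbenzoate of 11
Conditions: 2,4,6-(i-Pr)3C6H2CO2H, PPh3, DIAD, THF, 0 °C to rt
Reagents that add atoms: 2,4,6-triisopropylbenzoic acid CC(C)c1cc(C(C)C)c(C(=O)O)c(C(C)C)c1
Why: Mitsunobu esterification of the unhindered primary alcohol; the hindered benzoate will direct the lithiation at C8 and serve as the leaving group in the 1,2-migration.

Step 8
Reactants: 13 (±)-lavandulol
Product: 14 (S)-lavandulol
Conditions: lipase B from Candida antarctica (immobilised), vinyl acetate, hexane, 30 °C, stopped beyond half conversion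
Reagents that add atoms: none
Why: Lipase-catalysed kinetic resolution by transesterification: the R alcohol is acetylated faster, so running the reaction beyond half conversion should leave alcohol that is highly enriched in the S enantiomer, which is separated from the ester by chromatography.

Step 9
Reactants: 14 (S)-lavandulol
Product: 15 (S)-lavandulyl triisopropylsilyl ether
Conditions: i-Pr3SiCl, imidazole, DMF, rt
Reagents that add atoms: chlorotriisopropylsilane CC(C)[Si](Cl)(C(C)C)C(C)C
Why: Silylation; the bulky silyl ether withstands the alkyllithium base of the next step.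

Step 10
Reactants: 15 (S)-lavandulyl triisopropylsilyl ether
Product: 18 (3S)-6-methyl-2-methylidene-3-{[tri(propan-2-yl)silyl]oxymethyl}hept-5-en-1-ol (C2 alcohol), via allyllithium 16 (not isolated), via dimethyl allylboronate 17 (not isolated)
Conditions: n-BuLi, TMEDA, hexane, 0 °C to rt; B(OMe)3, THF, −78 °C; NaOH, H2O2, 0 °C
Reagents that add atoms: hydrogen peroxide OO
Why: Allylic lithiation, borylation and oxidation: the methyl group of the 1,1-disubstituted alkene is the kinetically most acidic allylic position (as in the lithiation of limonene at its isopropenyl methyl), the 2-substituted allyl anion has two equivalent CH2 termini so only one alcohol can result, and C10 lies outside the allyl system and keeps its configuration.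

Step 11
Reactants: 18 C2 alcohol
Product: 19 4-methoxybenzyl ether of 18
Conditions: NaH, 4-MeOC6H4CH2Cl, Bu4NI (cat.), THF/DMF, 0 °C to rt
Reagents that add atoms: 4-methoxybenzyl chloride COc1ccc(CCl)cc1
Why: Williamson etherification of the allylic alkoxide.

Step 12
Reactants: 19 4-methoxybenzyl ether of 18
Product: 20 (2S)-2-{3-[(4-methoxybenzyl)oxy]prop-1-en-2-yl}-5-methylhex-4-en-1-ol (C9 alcohol)
Conditions: Bu4NF, THF, rt
Reagents that add atoms: none
Why: Fluoride-induced cleavage of the silyl ether frees the C9 alcohol while the benzyl-type ether stays.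

Step 13
Reactants: 20 C9 alcohol
Product: 21 C9 iodide (20 with I in place of OH)
Conditions: I2, PPh3, imidazole, CH2Cl2, 0 °C
Reagents that add atoms: iodine II
Why: Appel-type iodination by SN2 displacement at the primary carbon C9; the adjacent stereocentre is not involved.

Step 14
Reactants: 21 C9 iodide
Product: 23 C9 pinacol boronic ester (20 with B(pin) in place of OH), via alkyllithium 22 (not isolated)
Conditions: t-BuLi (2.1 equiv), Et2O, −78 °C; then i-PrOB(pin), −78 °C to rt
Reagents that add atoms: 2-isopropoxy-4,4,5,5-tetramethyl-1,3,2-dioxaborolane CC(C)OB1OC(C)(C)C(C)(C)O1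
Why: Iodine–lithium exchange and trapping with a borate ester; the polar exchange at −78 °C avoids radical intermediates, which could rearrange the homoallylic system by 1,2-vinyl shift.

Step 15
Reactants: 12 2,4,6-triisopropylbenzoate of the C8 alcohol; 23 C9 pinacol boronic ester
Product: 26 (8S) C8 pinacol boronic ester joining both fragments, via lithiated benzoate 24 (not isolated), via boronate complex 25 (not isolated)
Conditions: s-BuLi, (+)-sparteine, Et2O, −78 °C; 23, −78 °C; then 35 °C
Reagents that add atoms: none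
Why: Sparteine-mediated lithiation–borylation (a Matteson-type 1,2-metallate rearrangement): s-BuLi/(+)-sparteine removes the pro-R hydrogen next to the ester oxygen, boronic ester 23 adds with retention, and on warming the C9 alkyl group migrates from boron to carbon anti to the departing benzoate, which joins the fragments and sets C8 under reagent control.

Step 16
Reactants: 26 C8 pinacol boronic ester
Product: 29 open-chain triether (C3–OSiEt3, C8 side chain OSiMe2t-Bu, C2–O-4-methoxybenzyl), via alkenylboronate complex 27 (not isolated), via iodo boronic ester 28 (not isolated)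
Conditions: CH2=C(Br)CH2OSiMe2t-Bu, t-BuLi, Et2O, −78 °C; 26, THF, −78 °C; I2, MeOH; NaOMe, MeOH, −78 °C to rt
Reagents that add atoms: 2-bromo-3-(tert-butyldimethylsilyloxy)prop-1-ene (as its 2-lithio derivative) C=C(Br)CO[Si](C)(C)C(C)(C)C
Why: Zweifel olefination: iodine activates the alkenyl group of the boronate complex, C8 migrates from boron to carbon with retention, and methoxide-induced anti elimination of boron and iodine leaves the 1,1-disubstituted alkene, so that C8 now has the S configuration of the target.

Step 17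
Reactants: 29 open-chain triether
Product: 30 C3 alcohol (29 without the triethylsilyl group)
Conditions: PPTS, MeOH/CH2Cl2, 0 °C
Reagents that add atoms: none
Why: Acid-catalysed methanolysis of the silyl ether; a primary triethylsilyl ether is cleaved much faster than the tert-butyldimethylsilyl ether, and the benzyl-type ether is inert.

Step 18
Reactants: 30 C3 alcohol
Product: 31 C3 iodide
Conditions: I2, PPh3, imidazole, CH2Cl2, 0 °C to rt
Reagents that add atoms: iodine II
Why: Appel-type iodination of the C3 alcohol by SN2 displacement.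

Step 19
Reactants: 31 C3 iodide
Product: 32 C3 phenyl sulfone
Conditions: PhSO2Na, DMF, 70 °C
Reagents that add atoms: sodium benzenesulfinate [Na+].[O-]S(=O)c1ccccc1
Why: SN2 S-alkylation of the sulfinate gives the sulfone at its final oxidation level, so that no sulfur oxidation is needed beside four alkenes.

Step 20
Reactants: 32 C3 phenyl sulfone
Product: 34 C3 bis(phenylsulfonyl) compound with C2–O-4-methoxybenzyl, via lithio sulfone 33 (not isolated)
Conditions: LiN(i-Pr)2 (2.2 equiv), THF, −78 °C; PhSO2F, −78 to 0 °C; aq NH4Cl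
Reagents that add atoms: benzenesulfonyl fluoride O=S(=O)(F)c1ccccc1
Why: Sulfonylation of the α-sulfonyl carbanion with a sulfonyl fluoride; the second equivalent of base takes up the much more acidic bis-sulfone as it forms, which drives the reaction to completion.

Step 21
Reactants: 34 bis-sulfone 4-methoxybenzyl ether
Product: 35 bis-sulfone C2 allylic alcohol
Conditions: DDQ, CH2Cl2/pH 7 buffer, 0 °C
Reagents that add atoms: none
Why: Oxidative cleavage of the 4-methoxybenzyl ether by hydride abstraction; silyl ether, bis-sulfone and alkenes are not affected under buffered conditions.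

Step 22
Reactants: 35 bis-sulfone C2 allylic alcohol
Product: 36 seco allylic methyl carbonate with CH(SO2Ph)2 on C4 (cyclisation precursor)
Conditions: ClCO2Me, pyridine, CH2Cl2, 0 °C
Reagents that add atoms: methyl chloroformate COC(=O)Cl
Why: O-Acylation of the primary allylic alcohol; pyridine is too weak a base to deprotonate the bis-sulfone.

Step 23
Reactants: 36 seco allylic methyl carbonate
Product: 37 bicyclo[8.2.0]dodecane with the bis-sulfone at C3
Conditions: Pd(PPh3)4 (10 mol %), 1,2-bis(diphenylphosphino)ethane (10 mol %), THF, 65 °C, 36 added over 12 h to a final 0.002 M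
Reagents that add atoms: none
Why: Zerovalent palladium ionises the allylic carbonate on C2 with loss of CO2, and the methoxide that results takes the acidic proton from the bis-sulfone at C3, so no base has to be added; the carbanion then attacks the π-allyl ligand and frees the catalyst. The reaction is the Tsuji–Trost allylic alkylation in its macrocyclising form, the closest known cases being medium and large carbocycles closed at bis(phenylsulfonyl)methine carbons under neutral carbonate conditions. The ten-membered ring closes by attack of the tethered carbanion on an allyl terminus that becomes a ring CH2, while the other terminus stays outside the ring as the methylene group; because both termini are CH2 groups on C1, either mode of attack gives the same ring and the same alkene. No stereocentre is formed and none of the five present lies at a reacting carbon, so all are carried through unchanged. The step needs cyclisation to outrun oligomerisation: slow addition to a dilute catalyst solution, the irreversible C–C bond formation and the absence of any second ionisable or electrophilic group (the C8 side chain is a silyl ether, not an enoate) secure this.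

Step 24
Reactants: 37 macrocyclic bis-sulfone
Product: 39 desulfonylated macrocycle (C8 side chain still silylated), via mono-sulfone 38 (not isolated)
Conditions: Na(Hg) (6 %), Na2HPO4, MeOH/THF, −20 to 0 °C
Reagents that add atoms: none
Why: Reductive desulfonylation by electron transfer from sodium amalgam: each sulfone leaves as sulfinate and the carbanion is protonated by methanol, so C3 becomes CH2; the low temperature and the fast second electron transfer at the metal surface should keep the transient C3 radical from opening the neighbouring cyclobutane.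

Step 25
Reactants: 39 desulfonylated macrocycle
Product: 40 macrocyclic allylic alcohol
Conditions: Bu4NF, THF, 0 °C to rt
Reagents that add atoms: none
Why: Fluoride-induced cleavage of the silyl ether.

Step 26
Reactants: 40 macrocyclic allylic alcohol
Product: 42 CNP0198062.1, via enal 41 (not isolated)
Conditions: TEMPO (cat.), PhI(OAc)2, CH2Cl2, rt; then t-BuOH, 2-methylbut-2-ene, NaClO2, NaH2PO4, H2O, 0 °C to rt
Reagents that add atoms: sodium chlorite [Na+].[O-]Cl=O
Why: Oxoammonium (TEMPO) oxidation of the allylic alcohol to the enal followed by Pinnick oxidation in the same flask; the chlorine scavenger protects the four alkenes from hypochlorous acid.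

Compound list
1 | 2-methylcyclopent-2-en-1-one | CC1=CCCC1=O | starting material
2 | bromomagnesium (3R)-2-methyl-3-(prop-1-en-2-yl)cyclopent-1-en-1-olate | Br[Mg]OC1=C(C)[C@@H](C(=C)C)CC1 | intermediate (not isolated)
3 | (2R,3R)-2-methyl-3-(prop-1-en-2-yl)-2-(prop-2-en-1-yl)cyclopentan-1-one | O=C1CC[C@H](C(=C)C)[C@@]1(C)CC=C | intermediate
4 | (2R,3R)-2-methyl-3-(prop-1-en-2-yl)-2-(prop-2-en-1-yl)-5-(trifluoroacetyl)cyclopentan-1-one (C5 unassigned) | O=C1C(C(=O)C(F)(F)F)C[C@H](C(=C)C)[C@@]1(C)CC=C | intermediate (not isolated)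
5 | (2R,3R)-5-diazo-2-methyl-3-(prop-1-en-2-yl)-2-(prop-2-en-1-yl)cyclopentan-1-one | O=C1C(=[N+]=[N-])C[C@H](C(=C)C)[C@@]1(C)CC=C | intermediate
6 | [(2R,3R)-2-methyl-3-(prop-1-en-2-yl)-2-(prop-2-en-1-yl)cyclobutylidene]methanone (ketene) | O=C=C2C[C@H](C(=C)C)[C@@]2(C)CC=C | intermediate (not isolated)
7 | methyl (1R,2R,3R)-2-methyl-3-(prop-1-en-2-yl)-2-(prop-2-en-1-yl)cyclobutane-1-carboxylate | COC(=O)[C@@H]2C[C@H](C(=C)C)[C@@]2(C)CC=C | intermediate
8 | [(1R,2R,3R)-2-methyl-3-(prop-1-en-2-yl)-2-(prop-2-en-1-yl)cyclobutyl]methanol | OC[C@@H]2C[C@H](C(=C)C)[C@@]2(C)CC=C | intermediate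
9 | triethylsilyl ether of 8 | CC[Si](CC)(CC)OC[C@@H]2C[C@H](C(=C)C)[C@@]2(C)CC=C | intermediate
10 | 2-(3-substituted propyl)-1,3,2-benzodioxaborole from hydroboration of the allyl group of 9, cyclobutane as in 8 | CC[Si](CC)(CC)OC[C@@H]2C[C@H](C(=C)C)[C@@]2(C)CCCB1Oc3ccccc3O1 | intermediate (not isolated)
11 | 9 with 3-hydroxypropyl in place of allyl (C8 alcohol), cyclobutane as in 8 | CC[Si](CC)(CC)OC[C@@H]2C[C@H](C(=C)C)[C@@]2(C)CCCO | intermediate
12 | 2,4,6-triisopropylbenzoate of 11 | CC[Si](CC)(CC)OC[C@@H]2C[C@H](C(=C)C)[C@@]2(C)CCCOC(=O)c1c(C(C)C)cc(C(C)C)cc1C(C)C | intermediate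
13 | (±)-lavandulol, 5-methyl-2-(prop-1-en-2-yl)hex-4-en-1-ol | CC(=C)C(CO)CC=C(C)C | starting material
14 | (S)-lavandulol, (2S)-5-methyl-2-(prop-1-en-2-yl)hex-4-en-1-ol | OC[C@H](C(=C)C)CC=C(C)C | intermediate
15 | (S)-lavandulyl triisopropylsilyl ether | CC(C)[Si](C(C)C)(C(C)C)OC[C@H](C(=C)C)CC=C(C)C | intermediate
16 | allyllithium: 15 lithiated at the isopropenyl methyl | CC(C)[Si](C(C)C)(C(C)C)OC[C@H](C(=C)C[Li])CC=C(C)C | intermediate (not isolated)
17 | dimethyl allylboronate: 15 carrying B(OMe)2 on the former isopropenyl methyl | CC(C)[Si](C(C)C)(C(C)C)OC[C@H](C(=C)CB(OC)OC)CC=C(C)C | intermediate (not isolated)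
18 | (3S)-6-methyl-2-methylidene-3-{[tri(propan-2-yl)silyl]oxymethyl}hept-5-en-1-ol | CC(C)[Si](C(C)C)(C(C)C)OC[C@H](C(=C)CO)CC=C(C)C | intermediate
19 | 4-methoxybenzyl ether of 18 | CC(C)[Si](C(C)C)(C(C)C)OC[C@H](C(=C)COCc1ccc(OC)cc1)CC=C(C)C | intermediate
20 | (2S)-2-{3-[(4-methoxybenzyl)oxy]prop-1-en-2-yl}-5-methylhex-4-en-1-ol | OC[C@H](C(=C)COCc1ccc(OC)cc1)CC=C(C)C | intermediate
21 | iodide of 20 (I in place of OH) | IC[C@H](C(=C)COCc1ccc(OC)cc1)CC=C(C)C | intermediate
22 | alkyllithium from 21 (Li in place of I) | [Li]C[C@H](C(=C)COCc1ccc(OC)cc1)CC=C(C)C | intermediate (not isolated)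
23 | pinacol boronic ester of the lavandulol fragment (B(pin) on C9) | CC1(C)OB(OC1(C)C)C[C@H](C(=C)COCc1ccc(OC)cc1)CC=C(C)C | intermediate
24 | (R)-α-lithiated benzoate: 12 with Li on C8 | CC[Si](CC)(CC)OC[C@@H]2C[C@H](C(=C)C)[C@@]2(C)CC[C@@H]([Li])OC(=O)c1c(C(C)C)cc(C(C)C)cc1C(C)C | intermediate (not isolated)
25 | lithium boronate complex of 24 and 23 (boron on C8, benzoate still on C8) | [Li+].CC[Si](CC)(CC)OC[C@@H]2C[C@H](C(=C)C)[C@@]2(C)CC[C@@H]([B-]3(C[C@H](C(=C)COCc4ccc(OC)cc4)CC=C(C)C)OC(C)(C)C(C)(C)O3)OC(=O)c1c(C(C)C)cc(C(C)C)cc1C(C)C | intermediate (not isolated)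
26 | (8S) secondary pinacol boronic ester: C3–OSiEt3 cyclobutane, B(pin) on C8, C9–C10 lavandulol unit with C2–O-4-methoxybenzyl | CC[Si](CC)(CC)OC[C@@H]2C[C@H](C(=C)C)[C@@]2(C)CC[C@H](B1OC(C)(C)C(C)(C)O1)C[C@H](C(=C)COCc1ccc(OC)cc1)CC=C(C)C | intermediate
27 | lithium alkenylboronate complex of 26 with 3-(tert-butyldimethylsilyloxy)prop-1-en-2-yl on boron | [Li+].CC[Si](CC)(CC)OC[C@@H]2C[C@H](C(=C)C)[C@@]2(C)CC[C@H]([B-]1(C(=C)CO[Si](C)(C)C(C)(C)C)OC(C)(C)C(C)(C)O1)C[C@H](C(=C)COCc1ccc(OC)cc1)CC=C(C)C | intermediate (not isolated)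
28 | β-iodo boronic ester after migration of C8 (new carbon unassigned) | CC[Si](CC)(CC)OC[C@@H]2C[C@H](C(=C)C)[C@@]2(C)CC[C@H](C(CI)(CO[Si](C)(C)C(C)(C)C)B1OC(C)(C)C(C)(C)O1)C[C@H](C(=C)COCc1ccc(OC)cc1)CC=C(C)C | intermediate (not isolated)
29 | open-chain triether: C3–OSiEt3, C8 bearing 3-(tert-butyldimethylsilyloxy)prop-1-en-2-yl, C2–O-4-methoxybenzyl; configuration at C4, C5, C8, C10, C12 as in 42 | CC[Si](CC)(CC)OC[C@@H]2C[C@H](C(=C)C)[C@@]2(C)CC[C@H](C(=C)CO[Si](C)(C)C(C)(C)C)C[C@H](C(=C)COCc1ccc(OC)cc1)CC=C(C)C | intermediate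
30 | C3 alcohol (29 without SiEt3) | OC[C@@H]2C[C@H](C(=C)C)[C@@]2(C)CC[C@H](C(=C)CO[Si](C)(C)C(C)(C)C)C[C@H](C(=C)COCc1ccc(OC)cc1)CC=C(C)C | intermediate
31 | C3 iodide | IC[C@@H]2C[C@H](C(=C)C)[C@@]2(C)CC[C@H](C(=C)CO[Si](C)(C)C(C)(C)C)C[C@H](C(=C)COCc1ccc(OC)cc1)CC=C(C)C | intermediate
32 | C3 phenyl sulfone | O=S(=O)(c1ccccc1)C[C@@H]2C[C@H](C(=C)C)[C@@]2(C)CC[C@H](C(=C)CO[Si](C)(C)C(C)(C)C)C[C@H](C(=C)COCc1ccc(OC)cc1)CC=C(C)C | intermediate
33 | α-lithio sulfone from 32 | [Li]C(S(=O)(=O)c1ccccc1)[C@@H]2C[C@H](C(=C)C)[C@@]2(C)CC[C@H](C(=C)CO[Si](C)(C)C(C)(C)C)C[C@H](C(=C)COCc1ccc(OC)cc1)CC=C(C)C | intermediate (not isolated)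
34 | bis(phenylsulfonyl)methyl compound with C2–O-4-methoxybenzyl | C(S(=O)(=O)c1ccccc1)(S(=O)(=O)c1ccccc1)[C@@H]2C[C@H](C(=C)C)[C@@]2(C)CC[C@H](C(=C)CO[Si](C)(C)C(C)(C)C)C[C@H](C(=C)COCc1ccc(OC)cc1)CC=C(C)C | intermediate
35 | bis-sulfone C2 allylic alcohol | C(S(=O)(=O)c1ccccc1)(S(=O)(=O)c1ccccc1)[C@@H]2C[C@H](C(=C)C)[C@@]2(C)CC[C@H](C(=C)CO[Si](C)(C)C(C)(C)C)C[C@H](C(=C)CO)CC=C(C)C | intermediate
36 | seco allylic methyl carbonate with bis(phenylsulfonyl)methyl on cyclobutane C4 (cyclisation precursor) | C(S(=O)(=O)c1ccccc1)(S(=O)(=O)c1ccccc1)[C@@H]2C[C@H](C(=C)C)[C@@]2(C)CC[C@H](C(=C)CO[Si](C)(C)C(C)(C)C)C[C@H](C(=C)COC(=O)OC)CC=C(C)C | intermediate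
37 | bicyclo[8.2.0]dodecane with C3 bis-sulfone and all five stereocentres | C=C1CC(S(=O)(=O)c3ccccc3)(S(=O)(=O)c3ccccc3)[C@@H]2C[C@H](C(=C)C)[C@@]2(C)CC[C@H](C(=C)CO[Si](C)(C)C(C)(C)C)C[C@H]1CC=C(C)C | intermediate
38 | macrocyclic C3 mono-sulfone (C3 unassigned) | C=C1CC(S(=O)(=O)c3ccccc3)[C@@H]2C[C@H](C(=C)C)[C@@]2(C)CC[C@H](C(=C)CO[Si](C)(C)C(C)(C)C)C[C@H]1CC=C(C)C | intermediate (not isolated)
39 | desulfonylated macrocycle, C8 side chain as tert-butyldimethylsilyl ether | C=C1CC[C@@H]2C[C@H](C(=C)C)[C@@]2(C)CC[C@H](C(=C)CO[Si](C)(C)C(C)(C)C)C[C@H]1CC=C(C)C | intermediate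
40 | macrocyclic allylic alcohol (C8 bearing 3-hydroxyprop-1-en-2-yl) | C=C1CC[C@@H]2C[C@H](C(=C)C)[C@@]2(C)CC[C@H](C(=C)CO)C[C@H]1CC=C(C)C | intermediate
41 | macrocyclic enal (C8 bearing 3-oxoprop-1-en-2-yl) | C=C1CC[C@@H]2C[C@H](C(=C)C)[C@@]2(C)CC[C@H](C(=C)C=O)C[C@H]1CC=C(C)C | intermediate (not isolated)
42 | CNP0198062.1, 2-[(1S,4S,6R,10R,12R)-1-methyl-7-methylidene-6-(3-methylbut-2-en-1-yl)-12-(prop-1-en-2-yl)bicyclo[8.2.0]dodecan-4-yl]prop-2-enoic acid | C=C1CC[C@@H]2C[C@H](C(=C)C)[C@@]2(C)CC[C@H](C(=C)C(=O)O)C[C@H]1CC=C(C)C | target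

Total step count: 26 steps. Longest linear sequence: 19 steps (steps 1–7 and 15–26; the lavandulol branch, steps 8–14 and 15–26, is equally long).

Steps most likely to fail

1. Step 23 (ring closure). The hindered tertiary carbanion next to the cyclobutane may add to the π-allyl too slowly, so that intermolecular alkylation and protonolysis of the allyl complex take over. Fallback without palladium: alcohol 35 is converted into the allylic chloride F1 (MsCl, LiCl, 2,4,6-collidine, DMF, 0 °C), and F1 is added slowly to Cs2CO3 and Bu4NI in MeCN at 60 °C. Intramolecular alkylation of the bis-sulfonyl carbanion, direct or allylically transposed, closes the same C2–C3 bond and gives the same alkene, which returns to the route at 37.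

2. Step 1 (conjugate addition and allylation). Facial discrimination in the copper-catalysed transfer of the sp2 Grignard group may be poor, and C-alkylation of the magnesium enolate may lag behind proton exchange. Fallback: 1 is treated with isopropenylmagnesium bromide and CuBr·SMe2 without ligand and the enolate is allylated as before, which gives the racemic trans ketone F2. Its enantiomers are separated by preparative chromatography on a chiral stationary phase, and the (2R,3R) isomer is 3.

3. Step 20 (second sulfonyl group). Sulfonylation of the hindered α-sulfonyl carbanion may stall through proton transfer from the acidic product or through slow attack at the sulfonyl fluoride. Fallback: 32 is deprotonated with LiN(i-Pr)2 and sulfenylated with PhSSPh to the α-(phenylthio) sulfone F3. The sulfide is then oxidised chemoselectively with H2O2 and catalytic (NH4)6Mo7O24·4H2O in EtOH at 0 °C, a system that leaves isolated alkenes alone, and this gives 34.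

Further compounds
F1 | step 23 | allylic chloride: 35 with the C2 hydroxyl replaced by chloride | C(S(=O)(=O)c1ccccc1)(S(=O)(=O)c1ccccc1)[C@@H]2C[C@H](C(=C)C)[C@@]2(C)CC[C@H](C(=C)CO[Si](C)(C)C(C)(C)C)C[C@H](C(=C)CCl)CC=C(C)C
F2 | step 1 | racemic trans ketone, (2R,3R)- and (2S,3S)-2-methyl-3-(prop-1-en-2-yl)-2-(prop-2-en-1-yl)cyclopentan-1-one | O=C1CC[C@H](C(=C)C)[C@@]1(C)CC=C.O=C1CC[C@@H](C(=C)C)[C@]1(C)CC=C
F3 | step 20 | α-(phenylthio) sulfone: 32 carrying SPh on C3 (C3 unassigned) | C(Sc1ccccc1)(S(=O)(=O)c1ccccc1)[C@@H]2C[C@H](C(=C)C)[C@@]2(C)CC[C@H](C(=C)CO[Si](C)(C)C(C)(C)C)C[C@H](C(=C)COCc1ccc(OC)cc1)CC=C(C)C
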